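Compound numbers 1–16 are those of the steps and the compound list below. The target is numbered as a 2,3-dihydrobenzofuran (O1, C2, C3, C3a, C4–C7, C7a); ring A is the benzo ring and ring B the aryl group on C2.

## Analysis of the target

Target 16 is a trans-2-aryl-3-(hydroxymethyl)-2,3-dihydrobenzofuran of the phenylcoumaran neolignan class: ring A (C3a–C7a) carries a methoxy group on C7 and a 3-hydroxypropyl chain on C5, the five-membered ring is O1–C2–C3 fused at C3a/C7a, and C2 bears ring B, a 4-hydroxy-3,5-dimethoxyphenyl group. There are two stereocentres, C2 (S) and C3 (R), on adjacent ring atoms; ring B and the CH2OH group lie on opposite faces, which is also the more stable relative arrangement. C2–O1 is a p-hydroxybenzyl aryl ether, so once the ring B phenol is free, acid or base can ionise it towards a p-quinone methide: C2 can then drift (towards trans) or the ring can open, whereas C3, an ordinary CH carrying CH2OH, is configurationally fixed. Further sensitive points are the free phenol, two primary alcohols that must be told apart from the phenolic oxygens during assembly, and two electron-rich arenes that do not tolerate strong oxidants. The ring itself is easy to close; what is hard is to obtain C3 in one absolute configuration and to close C2–O1 in a stereochemically defined way, since the biomimetic oxidative coupling delivers this skeleton only as a racemate. The strategy rests on the sequence O–C2–C3–C(exocyclic): with the exocyclic carbon at the carboxyl level these four atoms are the ring atoms of a β-lactone, and O1 of ring A, attached at C7a ortho to C3a, is five atoms from C2 and can take the strained C2–O bond over from the carboxyl oxygen.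

## Retrosynthetic reasoning

16 is first taken back to acid 15 without cutting a skeletal bond: the C3 hydroxymethyl carbon is raised to a carboxylic acid and the ring B phenol and the side-chain alcohol are masked as pivalates. This is the oxidation level that the next disconnection needs at C3. Forward, one aluminium hydride treatment must reduce the acid and strip both esters while leaving C2 and C3 alone.

In 15 the O1–C2 bond is cut and C2 is joined to the carboxyl oxygen instead, which gives β-lactone 13 with ring A's oxygen held as a silyl ether; oxetanone C3 is the future C3 and oxetanone C4 the future C2. The cut is placed here, and not at C7a–O1 or C3–C3a, because the lactone stores about 23 kcal/mol of strain in exactly the bond that has to be exchanged, so a neutral oxygen can displace it. The forward step has to make the ring A oxygen attack oxetanone C4 (5-exo-tet) under Lewis-acidic, non-basic conditions; a free phenoxide is avoided on purpose, since it would attack the lactone carbonyl (5-exo-trig acyl transfer) instead of C4. Displacement inverts C4, so 13 must be the trans lactone with C3 as in the target and C4 opposite to the target's C2. If the C4–O bond ionises before it is attacked, closure anti to the C3 carboxyl group gives the same trans acid, so both mechanisms converge.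

13 is cut across the four-membered ring at C3–C4 and at the acyl C–O bond, the two bonds that a ketene and an aldehyde form in a [2+2] cycloaddition. This leads to ketene 12, generated in the flask from acid chloride 9, and aldehyde 11. C3–C4 is the only C–C bond between the two halves of the molecule; making it here joins two fragments of similar size and sets both stereocentres in one catalytic step, with the ketene-derived centre (the one that cannot be corrected later) under the control of a chiral Lewis base. The forward reaction has to favour cross-addition over ketene dimerisation, choose one face of the ammonium enolate and give the trans isomer. The pivalate on ring B of 11 is kept so that the aldehyde stays electrophilic and the benzylic C4–O bond of 13 does not ionise too early.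

9 comes from acid 8, and the two-carbon acid arm of 8 from the allyl group of 6 by oxidative cleavage of the terminal C=C bond, via aldehyde 7. An allyl group is chosen as the masked CH2CO2H unit because it can be placed selectively on the one carbon of ring A that becomes C3a.

That carbon–carbon bond (future C3a to the CH2 carbon) is cut in the sense of an aromatic Claisen rearrangement: 6 is the silyl ether of phenol 5, 5 arises from allyl aryl ether 4, and 4 from 3, the allyl ether of 1, after acylation of the side-chain alcohol. 1 already carries the C7 methoxy group, the C5 three-carbon chain with its oxygen and the oxygen that becomes O1. Its para position is blocked and one ortho position is occupied, so the rearrangement of 4 can only deliver the allyl group of 2 to the required carbon.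

11 is the pivalate of 10, which supplies ring B with its oxygen pattern and the future C2 as the formyl carbon.

## Alternatives that were turned down

Alternative 1: closing C7a–O1 by nucleophilic aromatic substitution.
- Disconnection and key step: the aryl ether bond on the ring A side is cut. The precursor is the open-chain fluoro alcohol A2; a strong amide base forms its alkoxide, which displaces fluoride para to a formyl group and gives A1, the 5-formyl, O-benzyl, O-silyl protected dihydrobenzofuran.
- For: neither stereocentre takes part in the ring closure, so nothing can be inverted or scrambled there. On this point it is more secure than the chosen route, whose closure happens at C2.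
- Against: (a) A2 already contains both stereocentres, so the asymmetric C2–C3 bond construction is only moved to an earlier aldol-type step. (b) The fluoride sits between the C7 methoxy group and the C3a alkyl substituent and is activated by a single para formyl group; the negative charge of the Meisenheimer intermediate falls on the methoxy-bearing carbon, so substitution should be slow, while the basic alkoxide can add to the free aldehyde or fragment by retro-aldol-type cleavage. (c) The formyl group must then be extended by two carbons (olefination, hydrogenation, reduction) and three protecting groups removed. (d) The fluorinated ring A building block has to be made, whereas the chosen route takes ring A with chain, methoxy group and O1 from 1.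
- Comparison: the chosen strategy gives up the stereochemically inert closure but builds the C2–C3 bond, both centres and the leaving group for the closure in one step, and is shorter by roughly four steps.

Alternative 2: closing C3–C3a by aryl radical cyclisation with boron trapping.
- Disconnection and key step: the precursor is aryl iodide A4, in which ring A's oxygen is bound to an (S)-configured carbon that carries ring B and a vinyl group. Blue light and a diboron reagent in an amide solvent generate the C3a radical, which adds 5-exo to the vinyl group; the primary radical is borylated and converted to the pinacol boronate A3, whose C–B bond would later be oxidised to the C3 hydroxymethyl group.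
- For: the conditions are neutral and mild, no strained or decarboxylation-prone intermediate is involved, and the exocyclic carbon is functionalised in the ring-forming step. In functional-group tolerance it is stronger than the chosen route.
- Against: (a) C2 has to be enantiopure in A4 at a carbon that is benzylic, allylic and bound to a hindered 2,6-disubstituted phenol oxygen, so its etherification is exposed to SN1 and SN2' scrambling. (b) C3 is set only by 1,2-induction from C2 in an early transition state, for which the trans preference of a 2-aryl substituent is expected to be moderate, so a diastereomer mixture is likely. (c) Direct borylation of the aryl radical before cyclisation competes. (d) Oxidation, desilylation and debenzylation still follow.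
- Comparison: the chosen strategy sets C3 by a catalyst and C2 by a stereospecific, thermodynamically backed displacement, at a similar step count.

Alternative 3: [4+1] annulation of a ring A o-quinone methide with a chiral benzylic sulfur ylide.
- Disconnection and key step: both C2–C3 and O1–C2 are cut. A carbonate base eliminates sulfinate from sulfone A6 to give o-quinone methide A8, the ylide of an enantiopure sulfonium salt such as A7 (of the appropriate handedness) adds to its exocyclic carbon, and the phenoxide displaces the sulfide to give A5, the fully protected target.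
- For: it is the most convergent plan, forming the ring, two bonds and both stereocentres from two fragments in one flask, with the trans relationship expected from anti closure of the betaine. In step economy it is stronger than the chosen route by about three steps.
- Against: (a) The exocyclic carbon of A8 carries a CH2OSi group instead of the aryl group of well-behaved [4+1] partners, and such alkyl-type o-quinone methides tautomerise readily to o-hydroxystyrenes (here an enol ether) under basic conditions. (b) The absolute configuration depends on a stoichiometric chiral sulfide and on face discrimination in a fast, early addition of a semi-stabilised ylide to a short-lived electrophile, with no later step that could correct it. (c) The electron-rich benzylic ylide is open to sigmatropic rearrangement.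
- Comparison: the chosen strategy is longer, but its chirality source is catalytic, its two stereochemical events are separate and each has a known counterpart, and C2 is backed by the thermodynamic trans preference.

Key step: step 8

Assumption on the chemistry: one pseudoenantiomer of the cinchona catalyst is taken to deliver the 3S configuration in 13; it is identified by a test reaction, and the route is written for it.

## Route

Step 1
Reactants: 1 dihydroconiferyl alcohol [4-(3-hydroxypropyl)-2-methoxyphenol]; 2 allyl bromide
Product: 3 3-[4-(allyloxy)-3-methoxyphenyl]propan-1-ol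
Conditions: K2CO3, acetone, reflux
Reagents that add atoms: none
Why: Williamson etherification; K2CO3 deprotonates only the phenol, so the aliphatic alcohol stays free and only the aryl allyl ether should form.

Step 2
Reactants: 3 3-[4-(allyloxy)-3-methoxyphenyl]propan-1-ol
Product: 4 3-[4-(allyloxy)-3-methoxyphenyl]propyl pivalate
Conditions: PivCl, Et3N, 4-(dimethylamino)pyridine (cat.), CH2Cl2, 0 °C → rt
Reagents that add atoms: pivaloyl chloride, CC(C)(C)C(Cl)=O
Why: Acylation of the primary alcohol; the pivalate is chosen because it should withstand 200 °C, ozone, chlorite, oxalyl chloride and Lewis acids and is removed by hydride in step 10.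

Step 3
Reactants: 4 3-[4-(allyloxy)-3-methoxyphenyl]propyl pivalate
Product: 5 3-(3-allyl-4-hydroxy-5-methoxyphenyl)propyl pivalate
Conditions: N,N-diethylaniline, 200 °C
Reagents that add atoms: none
Why: Aromatic Claisen rearrangement ([3,3] shift, then tautomerisation); one ortho position carries the methoxy group and the para position the side chain, so the allyl group can only end up on the free ortho carbon, the future C3a.

Step 4
Reactants: 5 3-(3-allyl-4-hydroxy-5-methoxyphenyl)propyl pivalate
Product: 6 3-[3-allyl-5-methoxy-4-(triisopropylsilyloxy)phenyl]propyl pivalate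
Conditions: i-Pr3SiCl, imidazole, DMF, 50 °C
Reagents that add atoms: triisopropylsilyl chloride, CC(C)[Si](Cl)(C(C)C)C(C)C
Why: Silylation of a hindered phenol; the bulky triisopropylsilyl group is meant to keep the future O1 from being acylated in steps 6 and 8 and is given up in step 9.

Step 5
Reactants: 6 3-[3-allyl-5-methoxy-4-(triisopropylsilyloxy)phenyl]propyl pivalate
Product: 8 2-[3-methoxy-5-(3-pivaloyloxypropyl)-2-(triisopropylsilyloxy)phenyl]acetic acid, via arylacetaldehyde 7 (not isolated)
Conditions: O3, CH2Cl2, −78 °C; PPh3, −78 °C → rt; then NaClO2, NaH2PO4, 2-methyl-2-butene, t-BuOH/H2O, 0 °C → rt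
Reagents that add atoms: ozone, [O-][O+]=O; sodium chlorite, [Na+].[O-]Cl=O
Why: Ozonolysis of the terminal alkene, which reacts far faster than the arene at −78 °C, followed by chlorite (Pinnick) oxidation with a hypochlorite scavenger; the enolisable arylacetaldehyde 7 is oxidised crude to avoid self-condensation.

Step 6
Reactants: 8 2-[3-methoxy-5-(3-pivaloyloxypropyl)-2-(triisopropylsilyloxy)phenyl]acetic acid
Product: 9 2-[3-methoxy-5-(3-pivaloyloxypropyl)-2-(triisopropylsilyloxy)phenyl]acetyl chloride
Conditions: (COCl)2, DMF (cat.), CH2Cl2, 0 °C → rt; volatiles removed, used crude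
Reagents that add atoms: oxalyl chloride, O=C(Cl)C(Cl)=O
Why: Acid chloride formation through the chloroiminium (Vilsmeier-type) activation; all by-products are gases, so the crude chloride can go directly into step 8.

Step 7
Reactants: 10 syringaldehyde [4-hydroxy-3,5-dimethoxybenzaldehyde]
Product: 11 4-formyl-2,6-dimethoxyphenyl pivalate
Conditions: PivCl, Et3N, 4-(dimethylamino)pyridine (cat.), CH2Cl2, 0 °C → rt
Reagents that add atoms: pivaloyl chloride, CC(C)(C)C(Cl)=O
Why: Nucleophile-catalysed acylation of the hindered phenol; the ester removes the para oxygen's donor strength, which keeps the aldehyde electrophilic and the later lactone from ionising.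

Step 8
Reactants: 9 2-[3-methoxy-5-(3-pivaloyloxypropyl)-2-(triisopropylsilyloxy)phenyl]acetyl chloride; 11 4-formyl-2,6-dimethoxyphenyl pivalate
Product: 13 (3S,4R)-4-(3,5-dimethoxy-4-pivaloyloxyphenyl)-3-[3-methoxy-5-(3-pivaloyloxypropyl)-2-(triisopropylsilyloxy)phenyl]oxetan-2-one, via arylketene 12 (not isolated)
Conditions: O-trimethylsilylquinine or O-trimethylsilylquinidine (20 mol %, the pseudoenantiomer that leads to the required 3S configuration), Sc(OTf)3 (15 mol %), i-Pr2NEt (2.5 equiv), 11 (1.5 equiv), CH2Cl2, −40 °C, 9 added over 4 h
Reagents that add atoms: none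
Why: i-Pr2NEt dehydrohalogenates 9 to arylketene 12, which is kept dilute by slow addition. The quinuclidine nitrogen of the catalyst adds to the ketene carbonyl carbon to give a (Z)-ammonium enolate, this attacks the Sc(OTf)3-bound carbonyl of 11 to form the C3–C4 bond, and the metal alkoxide closes the oxetanone by 4-exo-trig attack on the acylammonium carbon, which releases the catalyst. The closest known reaction type is the cinchona Lewis base/metal Lewis acid cyclocondensation of acid chlorides with aldehydes; its variant with a metal triflate and aromatic aldehydes favours trans lactones, and arylacetyl chlorides give the same ammonium enolates that are used in the analogous β-lactam synthesis. C3 is set by the catalyst: the quinoline and silyloxy groups screen one face of the enolate, so with the appropriate pseudoenantiomer the aldehyde is taken up on the face that gives 3S. C4 is set relative to C3 in an open transition state in which the metal-bound aldehyde turns ring B away from ring A, which gives the trans (4R) isomer. The step needs cross-addition to beat ketene dimerisation (excess 11, slow addition), no acylation of the ring A oxygen (secured by the bulk of the triisopropylsilyl group) and no ionisation of the product (secured by the ring B pivalate). The 3S configuration is what must not fail: a cis lactone of the same C3 configuration would still be expected to converge on 15 if step 9 goes through ionisation at C4.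

Step 9
Reactants: 13 (3S,4R)-4-(3,5-dimethoxy-4-pivaloyloxyphenyl)-3-[3-methoxy-5-(3-pivaloyloxypropyl)-2-(triisopropylsilyloxy)phenyl]oxetan-2-one
Product: 15 (2S,3S)-2-(3,5-dimethoxy-4-pivaloyloxyphenyl)-7-methoxy-5-(3-pivaloyloxypropyl)-2,3-dihydrobenzofuran-3-carboxylic acid, via trimethylsilyl ester 14 (not isolated)
Conditions: Me3SiOTf (1.2 equiv), 2,6-di-tert-butyl-4-methylpyridine (0.3 equiv), CH2Cl2, −78 → −20 °C; then H2O, aq. citric acid, rt
Reagents that add atoms: none
Why: Silylation of the lactone carbonyl oxygen turns the strained benzylic C4–O bond into a leaving group (alkyl–oxygen cleavage of a β-lactone, the mode by which β-lactones are converted into cyclic ether acids by internal oxygen nucleophiles); the ring A oxygen captures C4 in a 5-exo-tet closure on the face opposite to the departing carboxylate, its silyl group passes to triflate, and silyl ester 14 is hydrolysed on work-up. Inversion at C4 of trans-13 gives the 2,3-trans acid, and if the bond ionises first, closure anti to the C3 ester group should give the same (2S,3S) product, since C3 is not touched under these non-basic conditions.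

Step 10
Reactants: 15 (2S,3S)-2-(3,5-dimethoxy-4-pivaloyloxyphenyl)-7-methoxy-5-(3-pivaloyloxypropyl)-2,3-dihydrobenzofuran-3-carboxylic acid
Product: 16 (2S,3R)-2-(4-hydroxy-3,5-dimethoxyphenyl)-3-(hydroxymethyl)-5-(3-hydroxypropyl)-7-methoxy-2,3-dihydrobenzofuran
Conditions: LiAlH4 (6 equiv), THF, 0 °C → rt; then EtOAc, 10% aq. citric acid, 0 °C
Reagents that add atoms: none
Why: Hydride reduction of the carboxylic acid (through its aluminium carboxylate) to the primary alcohol, with cleavage of the aryl and the alkyl pivalate by acyl reduction in the same operation; no bond to C2 or C3 is made or broken, and the descriptor at C3 changes from S to R only because CH2OH ranks below C2 where CO2H ranked above it.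

## Compound list

1 | dihydroconiferyl alcohol, 4-(3-hydroxypropyl)-2-methoxyphenol | COc1cc(CCCO)ccc1O | starting material
2 | allyl bromide | C=CCBr | starting material
3 | 3-[4-(allyloxy)-3-methoxyphenyl]propan-1-ol | COc1cc(CCCO)ccc1OCC=C | intermediate
4 | 3-[4-(allyloxy)-3-methoxyphenyl]propyl pivalate | COc1cc(CCCOC(=O)C(C)(C)C)ccc1OCC=C | intermediate
5 | 3-(3-allyl-4-hydroxy-5-methoxyphenyl)propyl pivalate | COc1cc(CCCOC(=O)C(C)(C)C)cc(CC=C)c1O | intermediate
6 | 3-[3-allyl-5-methoxy-4-(triisopropylsilyloxy)phenyl]propyl pivalate | COc1cc(CCCOC(=O)C(C)(C)C)cc(CC=C)c1O[Si](C(C)C)(C(C)C)C(C)C | intermediate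
7 | 3-[3-methoxy-5-(2-oxoethyl)-4-(triisopropylsilyloxy)phenyl]propyl pivalate | COc1cc(CCCOC(=O)C(C)(C)C)cc(CC=O)c1O[Si](C(C)C)(C(C)C)C(C)C | intermediate
8 | 2-[3-methoxy-5-(3-pivaloyloxypropyl)-2-(triisopropylsilyloxy)phenyl]acetic acid | COc1cc(CCCOC(=O)C(C)(C)C)cc(CC(=O)O)c1O[Si](C(C)C)(C(C)C)C(C)C | intermediate
9 | 2-[3-methoxy-5-(3-pivaloyloxypropyl)-2-(triisopropylsilyloxy)phenyl]acetyl chloride | COc1cc(CCCOC(=O)C(C)(C)C)cc(CC(Cl)=O)c1O[Si](C(C)C)(C(C)C)C(C)C | intermediate
10 | syringaldehyde, 4-hydroxy-3,5-dimethoxybenzaldehyde | COc1cc(C=O)cc(OC)c1O | starting material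
11 | 4-formyl-2,6-dimethoxyphenyl pivalate | COc1cc(C=O)cc(OC)c1OC(=O)C(C)(C)C | intermediate
12 | [3-methoxy-5-(3-pivaloyloxypropyl)-2-(triisopropylsilyloxy)phenyl]ketene | COc1cc(CCCOC(=O)C(C)(C)C)cc(C=C=O)c1O[Si](C(C)C)(C(C)C)C(C)C | intermediate
13 | (3S,4R)-4-(3,5-dimethoxy-4-pivaloyloxyphenyl)-3-[3-methoxy-5-(3-pivaloyloxypropyl)-2-(triisopropylsilyloxy)phenyl]oxetan-2-one (trans) | O=C1O[C@@H](c2cc(OC)c(OC(=O)C(C)(C)C)c(OC)c2)[C@@H]1c1cc(CCCOC(=O)C(C)(C)C)cc(OC)c1O[Si](C(C)C)(C(C)C)C(C)C | intermediate
14 | trimethylsilyl (2S,3S)-2-(3,5-dimethoxy-4-pivaloyloxyphenyl)-7-methoxy-5-(3-pivaloyloxypropyl)-2,3-dihydrobenzofuran-3-carboxylate | COc1cc([C@H]2Oc3c(OC)cc(CCCOC(=O)C(C)(C)C)cc3[C@@H]2C(=O)O[Si](C)(C)C)cc(OC)c1OC(=O)C(C)(C)C | intermediate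
15 | (2S,3S)-2-(3,5-dimethoxy-4-pivaloyloxyphenyl)-7-methoxy-5-(3-pivaloyloxypropyl)-2,3-dihydrobenzofuran-3-carboxylic acid (trans) | COc1cc([C@H]2Oc3c(OC)cc(CCCOC(=O)C(C)(C)C)cc3[C@@H]2C(=O)O)cc(OC)c1OC(=O)C(C)(C)C | intermediate
16 | (2S,3R)-2-(4-hydroxy-3,5-dimethoxyphenyl)-3-(hydroxymethyl)-5-(3-hydroxypropyl)-7-methoxy-2,3-dihydrobenzofuran (trans) | COc1cc([C@H]2Oc3c(OC)cc(CCCO)cc3[C@@H]2CO)cc(OC)c1O | target

## Step count and least certain steps

Total: 10 steps. Longest linear sequence: 9 steps (steps 1–6, 8, 9, 10); step 7 is a one-step branch.

Step 8 (key step). What may go wrong: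
- cross-addition losing out to dimerisation of ketene 12, because the ammonium enolate with an ortho-silyloxyaryl group is a hindered, stabilised nucleophile;
- lower trans and enolate-face selectivity than with alkyl ketenes, because the aryl group changes the size relationship in the open transition state;
- epimerisation of the acidic C3–H of 13 by the amine;
- ionisation of the lactone by the Lewis acid, followed by decarboxylation.

Fallback (auxiliary-controlled aldol, no β-lactone): acid chloride 9 acylates lithiated (4S)-4-benzyloxazolidin-2-one to give the N-arylacetyl oxazolidinone F1. Its boron (Z)-enolate (Bu2BOTf, i-Pr2NEt, CH2Cl2, −78 → 0 °C) adds to aldehyde 11 to give the Evans syn aldol adduct F2, in which the auxiliary fixes the α-carbon (the future C3). LiAlH4 removes the auxiliary reductively together with both pivalates and gives the silyl-protected tetraol F3. Bu4NF/AcOH frees the ring A phenol (pentaol F4). Catalytic p-TsOH in MeCN then ionises the p-hydroxybenzyl alcohol, and ring A's phenol closes the dihydrofuran trans to the C3 substituent, which returns to the route at 16. The carbinol configuration is lost in this closure, so only the α-centre needs control.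

Step 9. What may go wrong: after ionisation, loss of CO2 (fragmentation to the stilbene) may outrun capture of C4 by the hindered silyl ether oxygen, or the ring A oxygen may attack the activated carbonyl (acyl transfer).

Fallback (reduce first, close through the quinone methide): LiAlH4 opens lactone 13 by acyl reduction and removes both pivalates, giving the silyl-protected (1R,2R)-tetraol F5. Bu4NF/AcOH gives the (1R,2R)-pentaol F6, and catalytic p-TsOH in MeCN closes the ring as above, arriving at 16.

Step 6. What may go wrong: acylation of the ring A oxygen by its own acid chloride with loss of the silyl group (closure to a benzofuranone), helped by HCl and chloride.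

Fallback (no acid chloride): acid 8 is converted with pivaloyl chloride/i-Pr2NEt (CH2Cl2, 0 °C) into the mixed pivalic anhydride F7, which is fed directly to the catalyst system of step 8. The Lewis base is acylated at the less hindered arylacetyl carbonyl and deprotonation gives the same ammonium enolate, returning at 13.

Step 5. What may go wrong: attack of ozone on the electron-rich ring A, ring chlorination during the chlorite oxidation, and self-condensation of the arylacetaldehyde while it is handled.

Fallback (stepwise cleavage without ozone): dihydroxylation of 6 (K2OsO2(OH)4 cat., N-methylmorpholine N-oxide, acetone/H2O) gives the diol F8; NaIO4 cleaves it to aldehyde 7, which is oxidised at once with NaClO2 as in step 5, returning at 8.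

Step 10. What may go wrong: once the ring B pivalate is cleaved, expulsion of O1 from C2 by the aluminium phenoxide (quinone methide formation) and hydride capture, which is reductive opening of the dihydrofuran; incomplete reduction of the hindered carboxylate is the other risk.

Fallback (two chemoselective reductions): BH3·SMe2 (THF, 0 °C → rt) reduces only the acid of 15 and gives the bis-pivalate alcohol F9; i-Bu2AlH (CH2Cl2, −78 °C) then removes both pivalates at low temperature, arriving at 16.

## Further compounds

F1 | step 8 | (4S)-4-benzyl-3-{2-[3-methoxy-5-(3-pivaloyloxypropyl)-2-(triisopropylsilyloxy)phenyl]acetyl}oxazolidin-2-one | COc1cc(CCCOC(=O)C(C)(C)C)cc(CC(=O)N2[C@@H](Cc3ccccc3)COC2=O)c1O[Si](C(C)C)(C(C)C)C(C)C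
F2 | step 8 | (4S)-4-benzyl-3-{(2S,3S)-3-(3,5-dimethoxy-4-pivaloyloxyphenyl)-3-hydroxy-2-[3-methoxy-5-(3-pivaloyloxypropyl)-2-(triisopropylsilyloxy)phenyl]propanoyl}oxazolidin-2-one | O=C([C@H]([C@H](O)c3cc(OC)c(OC(=O)C(C)(C)C)c(OC)c3)c1cc(CCCOC(=O)C(C)(C)C)cc(OC)c1O[Si](C(C)C)(C(C)C)C(C)C)N2[C@@H](Cc4ccccc4)COC2=O
F3 | step 8 | (1S,2R)-1-(4-hydroxy-3,5-dimethoxyphenyl)-2-[5-(3-hydroxypropyl)-3-methoxy-2-(triisopropylsilyloxy)phenyl]propane-1,3-diol | OC[C@H]([C@H](O)c2cc(OC)c(O)c(OC)c2)c1cc(CCCO)cc(OC)c1O[Si](C(C)C)(C(C)C)C(C)C
F4 | step 8 | (1S,2R)-2-[2-hydroxy-5-(3-hydroxypropyl)-3-methoxyphenyl]-1-(4-hydroxy-3,5-dimethoxyphenyl)propane-1,3-diol | OC[C@H]([C@H](O)c2cc(OC)c(O)c(OC)c2)c1cc(CCCO)cc(OC)c1O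
F5 | step 9 | (1R,2R)-1-(4-hydroxy-3,5-dimethoxyphenyl)-2-[5-(3-hydroxypropyl)-3-methoxy-2-(triisopropylsilyloxy)phenyl]propane-1,3-diol | OC[C@H]([C@@H](O)c2cc(OC)c(O)c(OC)c2)c1cc(CCCO)cc(OC)c1O[Si](C(C)C)(C(C)C)C(C)C
F6 | step 9 | (1R,2R)-2-[2-hydroxy-5-(3-hydroxypropyl)-3-methoxyphenyl]-1-(4-hydroxy-3,5-dimethoxyphenyl)propane-1,3-diol | OC[C@H]([C@@H](O)c2cc(OC)c(O)c(OC)c2)c1cc(CCCO)cc(OC)c1O
F7 | step 6 | 2-[3-methoxy-5-(3-pivaloyloxypropyl)-2-(triisopropylsilyloxy)phenyl]acetic pivalic anhydride | COc1cc(CCCOC(=O)C(C)(C)C)cc(CC(=O)OC(=O)C(C)(C)C)c1O[Si](C(C)C)(C(C)C)C(C)C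
F8 | step 5 | 3-[3-(2,3-dihydroxypropyl)-5-methoxy-4-(triisopropylsilyloxy)phenyl]propyl pivalate (racemic) | COc1cc(CCCOC(=O)C(C)(C)C)cc(CC(O)CO)c1O[Si](C(C)C)(C(C)C)C(C)C
F9 | step 10 | 3-[(2S,3R)-2-(3,5-dimethoxy-4-pivaloyloxyphenyl)-3-(hydroxymethyl)-7-methoxy-2,3-dihydrobenzofuran-5-yl]propyl pivalate | COc1cc([C@H]2Oc3c(OC)cc(CCCOC(=O)C(C)(C)C)cc3[C@@H]2CO)cc(OC)c1OC(=O)C(C)(C)C
A1 | alternative 1 | (2S,3R)-2-(4-benzyloxy-3,5-dimethoxyphenyl)-3-(tert-butyldimethylsilyloxymethyl)-7-methoxy-2,3-dihydrobenzofuran-5-carbaldehyde | COc1cc([C@H]2Oc3c(OC)cc(C=O)cc3[C@@H]2CO[Si](C)(C)C(C)(C)C)cc(OC)c1OCc1ccccc1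
A2 | alternative 1 | (1S,2R)-1-(4-benzyloxy-3,5-dimethoxyphenyl)-3-(tert-butyldimethylsilyloxy)-2-(2-fluoro-5-formyl-3-methoxyphenyl)propan-1-ol | COc1cc([C@@H](O)[C@@H](CO[Si](C)(C)C(C)(C)C)c2cc(C=O)cc(OC)c2F)cc(OC)c1OCc1ccccc1
A3 | alternative 2 | (2S,3S)-2-(4-benzyloxy-3,5-dimethoxyphenyl)-5-[3-(tert-butyldimethylsilyloxy)propyl]-7-methoxy-3-[(4,4,5,5-tetramethyl-1,3,2-dioxaborolan-2-yl)methyl]-2,3-dihydrobenzofuran | COc1cc([C@H]2Oc3c(OC)cc(CCCO[Si](C)(C)C(C)(C)C)cc3[C@@H]2CB2OC(C)(C)C(C)(C)O2)cc(OC)c1OCc1ccccc1
A4 | alternative 2 | 2-{[(1S)-1-(4-benzyloxy-3,5-dimethoxyphenyl)prop-2-en-1-yl]oxy}-5-[3-(tert-butyldimethylsilyloxy)propyl]-1-iodo-3-methoxybenzene | COc1cc([C@H](C=C)Oc2c(I)cc(CCCO[Si](C)(C)C(C)(C)C)cc2OC)cc(OC)c1OCc1ccccc1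
A5 | alternative 3 | (2S,3R)-2-(4-benzyloxy-3,5-dimethoxyphenyl)-3-(tert-butyldimethylsilyloxymethyl)-5-[3-(tert-butyldimethylsilyloxy)propyl]-7-methoxy-2,3-dihydrobenzofuran | COc1cc([C@H]2Oc3c(OC)cc(CCCO[Si](C)(C)C(C)(C)C)cc3[C@@H]2CO[Si](C)(C)C(C)(C)C)cc(OC)c1OCc1ccccc1
A6 | alternative 3 | 2-[2-(tert-butyldimethylsilyloxy)-1-(4-methylphenylsulfonyl)ethyl]-4-[3-(tert-butyldimethylsilyloxy)propyl]-6-methoxyphenol (racemic) | COc1cc(CCCO[Si](C)(C)C(C)(C)C)cc(C(CO[Si](C)(C)C(C)(C)C)S(=O)(=O)c2ccc(C)cc2)c1O
A7 | alternative 3 | trans-1-(4-benzyloxy-3,5-dimethoxybenzyl)-2,5-dimethylthiolan-1-ium bromide (one enantiomer; configuration not encoded in the SMILES) | CC1CCC(C)[S+]1Cc1cc(OC)c(OCc2ccccc2)c(OC)c1.[Br-]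
A8 | alternative 3 | 6-[2-(tert-butyldimethylsilyloxy)ethylidene]-4-[3-(tert-butyldimethylsilyloxy)propyl]-2-methoxycyclohexa-2,4-dien-1-one (alkene geometry open) | COC1=CC(CCCO[Si](C)(C)C(C)(C)C)=CC(=CCO[Si](C)(C)C(C)(C)C)C1=O
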